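## Structural features

The target is an achiral tridepside: three benzene rings are joined head to tail by two aryl ester links, the carbonyl of ring A to O4 of ring B and the carbonyl of ring B to O4 of ring C, and ring C ends in a free carboxylic acid (numbering: in each ring C1 carries the carbonyl carbon and C6 the methyl group). Ring A is a 4-hydroxy-2,3-dimethoxy-6-methylbenzoyl unit, substituted everywhere except at C5; rings B and C are two identical orsellinate units with a hydroxyl at C2 and the acylated oxygen at C4. There is no stereocentre, so no two stereocentres stand next to each other and the whole problem is one of regiochemistry and chemoselectivity. The fragile groups are the two aryl esters (hydrolysis, transesterification and acyl migration under base or nucleophiles), the 2-hydroxy-6-methylbenzoic acid terminus (loss of CO2 on heating or in strong acid) and the electron-rich ring A phenol (oxidation). The real difficulty is the bookkeeping of five phenolic oxygens that must end up free, methylated or acylated at the right place; in a conventional assembly rings B and C each bring two hydroxyls of which only the one at C4 may be acylated. The key step exploits the fact that on rings B and C the C2 oxygen lies ortho to the ring's own ester carbonyl while the other ortho position, C6, is methylated, and that on ring A both ortho positions (C2 methoxy, C6 methyl) are occupied: an ester-directed C–H oxygenation therefore has exactly one site on ring B, one on ring C and none on ring A.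

## Logic of the disconnections

16 ⇒ 15. The O–CH2Ph bond of the ring C ester is cut. The free acid is the most delicate form of the molecule, so it is kept masked until the end and released by neutral hydrogenolysis. The forward step must spare two aryl esters and three phenols, which hydrogenolysis over Pd/C does.

15 ⇒ 12. The two C2–O bonds of rings B and C are cut together. Each oxygen sits ortho to an ester carbonyl that can hold a metal, and the second ortho position is blocked by methyl. The gain is that rings B and C become one and the same monophenol, so the depside assembly needs no choice between hydroxyls and no protection on these rings. The demand is a twofold directed C–H oxidation that tolerates ring A and the ester links. Checked position by position, 12 and 15 are consistent with 16, so their constitution stands. The design is tightened in three respects: the ring A phenol is converted on purpose into its trifluoroacetate 13 before catalyst and oxidant are added; K2S2O8 is used and no hypervalent iodine oxidant, which would attack ring A; and partial loss of the benzyl group in the acidic medium is made harmless because the next step removes it anyway.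

12 ⇒ 11. The O–Si bond on ring A is cut. The ring A phenol must be masked during both esterifications or it would be acylated itself. The forward step must remove the silyl group without cleaving or transposing either aryl ester.

11 ⇒ 10 + 8. The ester bond between the ring B carbonyl and O4 of ring C is cut. This splits off ring C as 8, whose single hydroxyl leaves no regiochemical question. The forward step is the acylation of a phenol by a benzoic acid with one ortho substituent.

10 ⇒ 9. The O–CH2Ph bond on the ring B carboxyl is cut. Carrying ring B as a benzyl ester lets the same building block 8 serve for ring B and for ring C and makes a separate phenol protection on ring B unnecessary. The hydrogenolysis must leave the silyl ether and the hindered aryl ester intact.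

9 ⇒ 6 + 8. The ester bond between the ring A carbonyl and O4 of ring B is cut. The demand is the acylation of a phenol by a 2,6-disubstituted benzoic acid.

8 ⇒ 7. The benzyl–oxygen bond is cut. The forward step must alkylate the carboxylate and leave the phenol free, which the difference in acidity secures.

6 ⇒ 4. The C1–CO2H bond of ring A is cut. The carboxyl stands between a methoxy group, which directs lithiation, and the methyl group, while the other free ring position lies next to a bulky, non-coordinating silyloxy group. The demand is regioselective ring metalation without attack at the benzylic methyl group.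

4 ⇒ 3 ⇒ 1. The O–Si bond and then the benzylic C–O bond are cut. The ring A methyl is traced to the formyl group of 1, whose oxygen pattern already matches ring A (free hydroxyl at the future C4, methoxy groups at the future C3 and C2). The demand is exhaustive reduction of the formyl group to methyl without touching the ring.

## Other disconnections considered

Alternative 1: The cut goes through ring A itself, at C1–C6 and C3–C4, and traces the arene to two acyclic esters. Forward, methyl 4-methoxy-3-oxobutanoate A1 and methyl (E)-but-2-enoate A2 would be joined by NaOMe in a Michael addition (C1–C6) followed by Dieckmann condensation (C3–C4) to give the dione A3. Dehydrogenation, for example by halogenation and loss of HX, would then give the resorcinol ester A4.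
- In its favour: the materials are cheap, the annulation is classical, and all substituents of ring A are placed by construction. On regiocontrol it is the better of the chosen plan, whose step 3 depends on a methoxy group out-directing a silyloxy group. The stereocentres of A3 are of no concern because aromatisation erases them.
- Against it here: A4 has hydroxyls at C2 and C4, whereas ring A needs a methyl ether at C2 and a free phenol at C4. The chelated C2 hydroxyl is the less reactive one, so C4 would have to be protected first, C2 methylated under forcing conditions, and the doubly ortho-substituted methyl ester saponified under conditions a silyl ether would hardly survive.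
- Structure: only ring A is addressed; the ester links and the two salicylate hydroxyls still need their own solution.
- Mechanism: enolate chemistry plus an oxidation-level adjustment stands against one directed metalation.
- Step economy: about six steps to an acid comparable with 6 against three in the chosen plan, although the alternative would scale more easily.

Alternative 2: The cut removes three bonds of ring C (C2–C3, C4–C5 and C1–C2) and traces this ring to the diazo ketone A5 and the siloxyalkyne A6. Forward, irradiation of A5 would trigger a photochemical Wolff rearrangement to a vinylketene, and [2+2] cycloaddition with A6 would give a cyclobutenone. Four-electron ring opening, six-electron electrocyclisation and tautomerisation would then give the phenol A7.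
- In its favour: the C2 hydroxyl of ring C is created by the annulation and the C4 oxygen emerges as a silyl ether, already told apart from it. Ring C would need no late C–H oxidation, and on this point the alternative is the better of the chosen plan, whose key step lies beyond known chemistry. The pericyclic cascade is also regiospecific.
- Against it here: the trimethylsilyl group at C3 must be taken off again, and A5 and A6 each need several steps, the former through diazomethane chemistry. After loss of both silyl groups the product is benzyl 2,4-dihydroxy-6-methylbenzoate A8, the same compound that the fallback to step 9 obtains as F2 in one step from a purchasable acid.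
- Structure: only ring C is made; ring B has the same pattern and would need a second annulation or another answer.
- Mechanism: a thermal and photochemical pericyclic sequence stands against a metal-mediated C–H functionalisation; the former is well understood, the latter is not yet shown on this substrate class.
- Step economy: clearly worse, since at least five steps build a ring that the chosen plan takes from 7 in one step plus its share of step 9.

Alternative 3: The cut removes the C6–CH3 and C1–CO2H bonds of ring A together and traces the ring to the chloroarene A9. Forward, A9 would be lithiated at the position flanked by chlorine and methoxy and would lose LiCl to give the C1–C6 aryne. MeMgBr would add at C6, the carbon remote from the methoxy group, so that the carbanion forms at C1 next to the inductively stabilising oxygen, and CO2 would capture it to give the acid A10, identical with 6.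
- In its favour: two carbon substituents are introduced in one operation, and the regiochemistry follows from aryne polarisation, a control element at least equal to the methoxy-directed metalation of step 3. Because A10 is 6, it would feed the chosen end-game unchanged.
- Against it here: A9 is not a stock compound and would take several steps to make. The base that generates the aryne, or a second aryl anion, can add to the aryne in place of MeMgBr, and excess MeMgBr competes with the arylmagnesium for CO2.
- Structure: only ring A is addressed.
- Mechanism: both plans are polar organometallic chemistry of similar risk.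
- Step economy: one step from A9 against three steps from 1, but longer overall once the preparation of A9 is counted. The question that the key step answers is not touched.

Key step: step 9

Remark on the chemistry: 1 and 7 are taken to be purchasable, and ring positions are numbered as in the target (C1 carbonyl-bearing, C6 methyl-bearing) also for compounds in which the C2 oxygen is still missing.

## Steps

Step 1
Reactants: 1 3-hydroxy-4,5-dimethoxybenzaldehyde
Product: 3 2,3-dimethoxy-5-methylphenol, via 5-(hydroxymethyl)-2,3-dimethoxyphenol 2 (not isolated)
Conditions: H2 (3 bar), Pd/C (10 wt %), AcOH, HCl (cat.), 40 °C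
Reagents that add atoms: none
Why: Catalytic hydrogenation of the aryl aldehyde to the benzylic alcohol 2 followed by acid-promoted benzylic hydrogenolysis, which the para methoxy group assists; phenol and methyl ethers are inert under these conditions.

Step 2
Reactants: 3 2,3-dimethoxy-5-methylphenol
Product: 4 (2,3-dimethoxy-5-methylphenoxy)triisopropylsilane
Conditions: TIPSCl (1.2 equiv), imidazole (2.5 equiv), DMF, 25 °C
Reagents that add atoms: triisopropylsilyl chloride, CC(C)[Si](Cl)(C(C)C)C(C)C
Why: Imidazole-promoted silylation of a phenol; the bulky silyl ether withstands organolithium reagents, carbodiimide couplings and hydrogenolysis and shields the ring position next to it.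

Step 3
Reactants: 4 (2,3-dimethoxy-5-methylphenoxy)triisopropylsilane
Product: 6 2,3-dimethoxy-6-methyl-4-(triisopropylsilyloxy)benzoic acid, via ring A aryllithium 5 (not isolated)
Conditions: s-BuLi (1.3 equiv), TMEDA (1.3 equiv), THF, −78 → −30 °C; CO2 (g), −78 → 25 °C; 1 M HCl to pH 3
Reagents that add atoms: carbon dioxide, O=C=O
Why: Directed ortho-metalation followed by carboxylation: the methoxy group directs lithiation to the ring carbon between itself and the methyl group (the future C1 of ring A), whereas the triisopropylsilyloxy group neither binds lithium nor leaves room at its own ortho position; the para relation of lithium and silyloxy rules out silyl migration.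

Step 4
Reactants: 7 4-hydroxy-2-methylbenzoic acid
Product: 8 benzyl 4-hydroxy-2-methylbenzoate
Conditions: BnBr (1.05 equiv), KHCO3 (1.2 equiv), DMF, 40 °C
Reagents that add atoms: benzyl bromide, BrCc1ccccc1
Why: Chemoselective SN2 O-alkylation of the carboxylate; KHCO3 deprotonates the acid but not the phenol, so the hydroxyl stays free.

Step 5
Reactants: 6 2,3-dimethoxy-6-methyl-4-(triisopropylsilyloxy)benzoic acid; 8 benzyl 4-hydroxy-2-methylbenzoate
Product: 9 benzyl 4-{[2,3-dimethoxy-6-methyl-4-(triisopropylsilyloxy)benzoyl]oxy}-2-methylbenzoate
Conditions: DCC (1.2 equiv), DMAP (0.2 equiv), CH2Cl2, 0 → 25 °C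
Reagents that add atoms: none
Why: Steglich esterification; DMAP carries the acyl group of the O-acylisourea to the only hydroxyl of 8, so the ring A to ring B ester forms without a regiochemical question.

Step 6
Reactants: 9 benzyl 4-{[2,3-dimethoxy-6-methyl-4-(triisopropylsilyloxy)benzoyl]oxy}-2-methylbenzoate
Product: 10 4-{[2,3-dimethoxy-6-methyl-4-(triisopropylsilyloxy)benzoyl]oxy}-2-methylbenzoic acid
Conditions: H2 (1 atm), Pd/C (10 wt %), EtOAc, 25 °C
Reagents that add atoms: none
Why: Hydrogenolysis of the benzyl ester; the aryl ester, the silyl ether and the methyl ethers are not reduced under these neutral conditions.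

Step 7
Reactants: 10 4-{[2,3-dimethoxy-6-methyl-4-(triisopropylsilyloxy)benzoyl]oxy}-2-methylbenzoic acid; 8 benzyl 4-hydroxy-2-methylbenzoate
Product: 11 benzyl 4-[(4-{[2,3-dimethoxy-6-methyl-4-(triisopropylsilyloxy)benzoyl]oxy}-2-methylbenzoyl)oxy]-2-methylbenzoate
Conditions: DCC (1.2 equiv), DMAP (0.1 equiv), CH2Cl2, 0 → 25 °C
Reagents that add atoms: none
Why: Second Steglich esterification, now with an acid that has only one ortho substituent; the ester already present is a 2,6-disubstituted benzoate and should resist acyl transfer by DMAP.

Step 8
Reactants: 11 benzyl 4-[(4-{[2,3-dimethoxy-6-methyl-4-(triisopropylsilyloxy)benzoyl]oxy}-2-methylbenzoyl)oxy]-2-methylbenzoate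
Product: 12 benzyl 4-({4-[(4-hydroxy-2,3-dimethoxy-6-methylbenzoyl)oxy]-2-methylbenzoyl}oxy)-2-methylbenzoate
Conditions: TBAF (1.1 equiv), AcOH (1.5 equiv), THF, 0 °C
Reagents that add atoms: none
Why: Fluoride-induced cleavage of the aryl silyl ether; buffering by AcOH keeps the released phenol protonated so that neither aryl ester is cleaved or transposed.

Step 9
Reactants: 12 benzyl 4-({4-[(4-hydroxy-2,3-dimethoxy-6-methylbenzoyl)oxy]-2-methylbenzoyl}oxy)-2-methylbenzoate
Product: 15 benzyl 2-hydroxy-4-({2-hydroxy-4-[(4-hydroxy-2,3-dimethoxy-6-methylbenzoyl)oxy]-6-methylbenzoyl}oxy)-6-methylbenzoate (benzyl ester of the target), via ring A trifluoroacetate 13 (not isolated), via tris(trifluoroacetate) 14 (not isolated)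
Conditions: (CF3CO)2O/CF3CO2H (1:3), 25 °C, 30 min; [RuCl2(p-cymene)]2 (5 mol %), K2S2O8 (4 equiv), 80 °C; evaporate, then MeOH, 25 °C
Reagents that add atoms: trifluoroacetic acid, OC(=O)C(F)(F)F (its carboxylate oxygen becomes each new phenolic oxygen; the pool exchanges with trifluoroacetic anhydride, O=C(OC(=O)C(F)(F)F)C(F)(F)F)
Why: Proposed new method: each ester carbonyl oxygen should bind the cationic divalent ruthenium trifluoroacetate formed from [RuCl2(p-cymene)]2 in CF3CO2H, and carboxylate-assisted metalation of the only ortho C–H (C2–H of ring B and of ring C) should give five-membered ruthenacycles. Oxidation by K2S2O8 to tetravalent ruthenium and C–O reductive elimination with trifluoroacetate should deliver the aryl trifluoroacetates, so that 14 carries three such esters, all of which methanol cleaves on work-up. The closest known reaction type is the ruthenium-catalysed ester-directed ortho C–H hydroxylation of simple alkyl benzoates in CF3CO2H/(CF3CO)2O; new here are the twofold use on one molecule and an aryl ester (that of ring B) as directing group. No ring is closed and no stereocentre is formed. Site selectivity is needed among the seven C–H bonds of rings A to C and rests on the substrate: rings B and C each have one C–H ortho to the carbonyl, the other ortho position carries the methyl group that also stops a second oxidation, and ring A has none. Five-membered chelation through the acyl ring should outrun the six-membered alternative through the aryloxy ring, which would lead to C3 or C5. Ring A is shielded because its phenol is turned into the electron-poor trifluoroacetate 13 before catalyst and oxidant are added. Partial acidolysis of the benzyl ester would not matter, since step 10 removes that group in any case.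

Step 10
Reactants: 15 benzyl 2-hydroxy-4-({2-hydroxy-4-[(4-hydroxy-2,3-dimethoxy-6-methylbenzoyl)oxy]-6-methylbenzoyl}oxy)-6-methylbenzoate
Product: 16 2-hydroxy-4-({2-hydroxy-4-[(4-hydroxy-2,3-dimethoxy-6-methylbenzoyl)oxy]-6-methylbenzoyl}oxy)-6-methylbenzoic acid
Conditions: H2 (1 atm), Pd/C (10 wt %), EtOAc, 25 °C
Reagents that add atoms: none
Why: Hydrogenolysis of the benzyl ester under neutral conditions at room temperature, which avoids both cleavage of the aryl esters and decarboxylation of the 2-hydroxybenzoic acid.

## Compound list

1 | 3-hydroxy-4,5-dimethoxybenzaldehyde | COc1cc(C=O)cc(O)c1OC | starting material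
2 | 5-(hydroxymethyl)-2,3-dimethoxyphenol | COc1cc(CO)cc(O)c1OC | intermediate
3 | 2,3-dimethoxy-5-methylphenol | COc1cc(C)cc(O)c1OC | intermediate
4 | (2,3-dimethoxy-5-methylphenoxy)triisopropylsilane | COc1cc(C)cc(O[Si](C(C)C)(C(C)C)C(C)C)c1OC | intermediate
5 | [2,3-dimethoxy-6-methyl-4-(triisopropylsilyloxy)phenyl]lithium | [Li]c1c(C)cc(O[Si](C(C)C)(C(C)C)C(C)C)c(OC)c1OC | intermediate
6 | 2,3-dimethoxy-6-methyl-4-(triisopropylsilyloxy)benzoic acid | COc1c(O[Si](C(C)C)(C(C)C)C(C)C)cc(C)c(C(=O)O)c1OC | intermediate
7 | 4-hydroxy-2-methylbenzoic acid | Cc1cc(O)ccc1C(=O)O | starting material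
8 | benzyl 4-hydroxy-2-methylbenzoate | Cc1cc(O)ccc1C(=O)OCc1ccccc1 | intermediate
9 | benzyl 4-{[2,3-dimethoxy-6-methyl-4-(triisopropylsilyloxy)benzoyl]oxy}-2-methylbenzoate | COc1c(O[Si](C(C)C)(C(C)C)C(C)C)cc(C)c(C(=O)Oc2ccc(C(=O)OCc3ccccc3)c(C)c2)c1OC | intermediate
10 | 4-{[2,3-dimethoxy-6-methyl-4-(triisopropylsilyloxy)benzoyl]oxy}-2-methylbenzoic acid | COc1c(O[Si](C(C)C)(C(C)C)C(C)C)cc(C)c(C(=O)Oc2ccc(C(=O)O)c(C)c2)c1OC | intermediate
11 | benzyl 4-[(4-{[2,3-dimethoxy-6-methyl-4-(triisopropylsilyloxy)benzoyl]oxy}-2-methylbenzoyl)oxy]-2-methylbenzoate | COc1c(O[Si](C(C)C)(C(C)C)C(C)C)cc(C)c(C(=O)Oc2ccc(C(=O)Oc3ccc(C(=O)OCc4ccccc4)c(C)c3)c(C)c2)c1OC | intermediate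
12 | benzyl 4-({4-[(4-hydroxy-2,3-dimethoxy-6-methylbenzoyl)oxy]-2-methylbenzoyl}oxy)-2-methylbenzoate | COc1c(O)cc(C)c(C(=O)Oc2ccc(C(=O)Oc3ccc(C(=O)OCc4ccccc4)c(C)c3)c(C)c2)c1OC | intermediate
13 | benzyl 4-[(4-{[2,3-dimethoxy-6-methyl-4-(trifluoroacetoxy)benzoyl]oxy}-2-methylbenzoyl)oxy]-2-methylbenzoate | COc1c(OC(=O)C(F)(F)F)cc(C)c(C(=O)Oc2ccc(C(=O)Oc3ccc(C(=O)OCc4ccccc4)c(C)c3)c(C)c2)c1OC | intermediate
14 | benzyl 4-[(4-{[2,3-dimethoxy-6-methyl-4-(trifluoroacetoxy)benzoyl]oxy}-2-methyl-6-(trifluoroacetoxy)benzoyl)oxy]-2-methyl-6-(trifluoroacetoxy)benzoate | COc1c(OC(=O)C(F)(F)F)cc(C)c(C(=O)Oc2cc(C)c(C(=O)Oc3cc(C)c(C(=O)OCc4ccccc4)c(OC(=O)C(F)(F)F)c3)c(OC(=O)C(F)(F)F)c2)c1OC | intermediate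
15 | benzyl 2-hydroxy-4-({2-hydroxy-4-[(4-hydroxy-2,3-dimethoxy-6-methylbenzoyl)oxy]-6-methylbenzoyl}oxy)-6-methylbenzoate | COc1c(O)cc(C)c(C(=O)Oc2cc(C)c(C(=O)Oc3cc(C)c(C(=O)OCc4ccccc4)c(O)c3)c(O)c2)c1OC | intermediate
16 | 2-hydroxy-4-({2-hydroxy-4-[(4-hydroxy-2,3-dimethoxy-6-methylbenzoyl)oxy]-6-methylbenzoyl}oxy)-6-methylbenzoic acid | COc1c(O)cc(C)c(C(=O)Oc2cc(C)c(C(=O)Oc3cc(C)c(C(=O)O)c(O)c3)c(O)c2)c1OC | target

## Step count and least certain steps

Total: 10 steps. Longest linear sequence: 9 steps (steps 1, 2, 3, 5, 6, 7, 8, 9, 10, from 1 to 16); step 4 lies on a one-step branch.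

Step 9 (key step, proposed new method). Most likely to go wrong:
- Incomplete twofold oxidation: the aryl ester carbonyl of ring B is a weaker donor than an alkyl ester carbonyl, so the reaction may stop after one hydroxylation.
- Oxidative degradation of ring A or benzylic oxidation by the persulfate.
- Acid-driven acyl exchange at the depside links in hot CF3CO2H/(CF3CO)2O.
- Metalation through a six-membered chelate on the aryloxy side, which would oxygenate next to an acyloxy group.

The fallback uses known depside chemistry, sets out from 6 and comes back to the route at 15.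
- Purchased 2,4-dihydroxy-6-methylbenzoic acid F1 would be benzylated (BnBr, KHCO3, DMF) to benzyl 2,4-dihydroxy-6-methylbenzoate F2.
- 6 would be esterified (DCC, DMAP, CH2Cl2) at the C4 hydroxyl of F2, the C2 hydroxyl being tied up in a hydrogen bond to the ester carbonyl, to give benzyl 4-{[2,3-dimethoxy-6-methyl-4-(triisopropylsilyloxy)benzoyl]oxy}-2-hydroxy-6-methylbenzoate F3.
- Hydrogenolysis (H2, Pd/C, EtOAc) would give 4-{[2,3-dimethoxy-6-methyl-4-(triisopropylsilyloxy)benzoyl]oxy}-2-hydroxy-6-methylbenzoic acid F4.
- Condensation of F4 with a second portion of F2 by the classical (CF3CO)2O method in toluene, which tolerates the free C2 hydroxyl, would give benzyl 4-[(4-{[2,3-dimethoxy-6-methyl-4-(triisopropylsilyloxy)benzoyl]oxy}-2-hydroxy-6-methylbenzoyl)oxy]-2-hydroxy-6-methylbenzoate F5.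
- TBAF buffered by AcOH would then release 15.

Step 3. Most likely to go wrong: competing deprotonation of the benzylic methyl group, or sluggish ring metalation because the directing methoxy group is crowded by its neighbour, leading to mixtures of carboxylic acids. The fallback sets out from 4 and comes back at 6. Electrophilic bromination (NBS, MeCN, 0 °C) para to the silyloxy group and away from the bulky silyl ether would give (4-bromo-2,3-dimethoxy-5-methylphenoxy)triisopropylsilane F6. Bromine–lithium exchange (n-BuLi, THF, −78 °C) would give 5 at a defined position, and CO2 followed by acidification would give 6.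

Step 5. Most likely to go wrong: slow acyl transfer from the hindered O-acylisourea of the 2,6-disubstituted acid, so that rearrangement to the N-acylurea consumes the acid. The fallback sets out from 6 and comes back at 9. Oxalyl chloride with catalytic DMF in CH2Cl2 would give 2,3-dimethoxy-6-methyl-4-(triisopropylsilyloxy)benzoyl chloride F7, a small and highly reactive electrophile, which would acylate 8 in the presence of Et3N and catalytic DMAP.

Step 8. Most likely to go wrong: fluoride- or phenoxide-induced cleavage or transposition of the less hindered ester between rings B and C while the silyl group is removed. The fallback sets out from 9 and comes back at 12. It moves the fluoride step to a stage where only the hindered ester is present and replaces the silyl group by one that acid removes.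
- Buffered TBAF on 9 would give benzyl 4-[(4-hydroxy-2,3-dimethoxy-6-methylbenzoyl)oxy]-2-methylbenzoate F8.
- Boc2O with catalytic DMAP would give benzyl 4-({4-[(tert-butoxycarbonyl)oxy]-2,3-dimethoxy-6-methylbenzoyl}oxy)-2-methylbenzoate F9.
- Hydrogenolysis would give 4-({4-[(tert-butoxycarbonyl)oxy]-2,3-dimethoxy-6-methylbenzoyl}oxy)-2-methylbenzoic acid F10.
- Steglich esterification with 8 would give benzyl 4-{[4-({4-[(tert-butoxycarbonyl)oxy]-2,3-dimethoxy-6-methylbenzoyl}oxy)-2-methylbenzoyl]oxy}-2-methylbenzoate F11.
- CF3CO2H in CH2Cl2 at 25 °C would cleave the carbonate and give 12.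

## Further compounds

F1 | step 9 | 2,4-dihydroxy-6-methylbenzoic acid (purchased) | Cc1cc(O)cc(O)c1C(=O)O
F2 | step 9 | benzyl 2,4-dihydroxy-6-methylbenzoate | Cc1cc(O)cc(O)c1C(=O)OCc1ccccc1
F3 | step 9 | benzyl 4-{[2,3-dimethoxy-6-methyl-4-(triisopropylsilyloxy)benzoyl]oxy}-2-hydroxy-6-methylbenzoate | COc1c(O[Si](C(C)C)(C(C)C)C(C)C)cc(C)c(C(=O)Oc2cc(C)c(C(=O)OCc3ccccc3)c(O)c2)c1OC
F4 | step 9 | 4-{[2,3-dimethoxy-6-methyl-4-(triisopropylsilyloxy)benzoyl]oxy}-2-hydroxy-6-methylbenzoic acid | COc1c(O[Si](C(C)C)(C(C)C)C(C)C)cc(C)c(C(=O)Oc2cc(C)c(C(=O)O)c(O)c2)c1OC
F5 | step 9 | benzyl 4-[(4-{[2,3-dimethoxy-6-methyl-4-(triisopropylsilyloxy)benzoyl]oxy}-2-hydroxy-6-methylbenzoyl)oxy]-2-hydroxy-6-methylbenzoate | COc1c(O[Si](C(C)C)(C(C)C)C(C)C)cc(C)c(C(=O)Oc2cc(C)c(C(=O)Oc3cc(C)c(C(=O)OCc4ccccc4)c(O)c3)c(O)c2)c1OC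
F6 | step 3 | (4-bromo-2,3-dimethoxy-5-methylphenoxy)triisopropylsilane | COc1c(O[Si](C(C)C)(C(C)C)C(C)C)cc(C)c(Br)c1OC
F7 | step 5 | 2,3-dimethoxy-6-methyl-4-(triisopropylsilyloxy)benzoyl chloride | COc1c(O[Si](C(C)C)(C(C)C)C(C)C)cc(C)c(C(=O)Cl)c1OC
F8 | step 8 | benzyl 4-[(4-hydroxy-2,3-dimethoxy-6-methylbenzoyl)oxy]-2-methylbenzoate | COc1c(O)cc(C)c(C(=O)Oc2ccc(C(=O)OCc3ccccc3)c(C)c2)c1OC
F9 | step 8 | benzyl 4-({4-[(tert-butoxycarbonyl)oxy]-2,3-dimethoxy-6-methylbenzoyl}oxy)-2-methylbenzoate | COc1c(OC(=O)OC(C)(C)C)cc(C)c(C(=O)Oc2ccc(C(=O)OCc3ccccc3)c(C)c2)c1OC
F10 | step 8 | 4-({4-[(tert-butoxycarbonyl)oxy]-2,3-dimethoxy-6-methylbenzoyl}oxy)-2-methylbenzoic acid | COc1c(OC(=O)OC(C)(C)C)cc(C)c(C(=O)Oc2ccc(C(=O)O)c(C)c2)c1OC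
F11 | step 8 | benzyl 4-{[4-({4-[(tert-butoxycarbonyl)oxy]-2,3-dimethoxy-6-methylbenzoyl}oxy)-2-methylbenzoyl]oxy}-2-methylbenzoate | COc1c(OC(=O)OC(C)(C)C)cc(C)c(C(=O)Oc2ccc(C(=O)Oc3ccc(C(=O)OCc4ccccc4)c(C)c3)c(C)c2)c1OC
A1 | alternative 1 | methyl 4-methoxy-3-oxobutanoate | COCC(=O)CC(=O)OC
A2 | alternative 1 | methyl (E)-but-2-enoate | C/C=C/C(=O)OC
A3 | alternative 1 | methyl 3-methoxy-6-methyl-2,4-dioxocyclohexane-1-carboxylate (mixture of stereoisomers and enol forms) | COC1C(=O)CC(C)C(C(=O)OC)C1=O
A4 | alternative 1 | methyl 2,4-dihydroxy-3-methoxy-6-methylbenzoate | COC(=O)c1c(C)cc(O)c(OC)c1O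
A5 | alternative 2 | benzyl (E)-5-diazo-3-methyl-4-oxopent-2-enoate | O=C(OCc1ccccc1)/C=C(\C)C(=O)C=[N+]=[N-]
A6 | alternative 2 | triisopropylsilyl (trimethylsilyl)ethynyl ether | CC(C)[Si](OC#C[Si](C)(C)C)(C(C)C)C(C)C
A7 | alternative 2 | benzyl 2-hydroxy-6-methyl-4-(triisopropylsilyloxy)-3-(trimethylsilyl)benzoate | Cc1cc(O[Si](C(C)C)(C(C)C)C(C)C)c([Si](C)(C)C)c(O)c1C(=O)OCc1ccccc1
A8 | alternative 2 | benzyl 2,4-dihydroxy-6-methylbenzoate | Cc1cc(O)cc(O)c1C(=O)OCc1ccccc1
A9 | alternative 3 | (5-chloro-2,3-dimethoxyphenoxy)triisopropylsilane | COc1cc(Cl)cc(O[Si](C(C)C)(C(C)C)C(C)C)c1OC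
A10 | alternative 3 | 2,3-dimethoxy-6-methyl-4-(triisopropylsilyloxy)benzoic acid | COc1c(O[Si](C(C)C)(C(C)C)C(C)C)cc(C)c(C(=O)O)c1OC
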